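(Readings and results are simulated from invented constants; the scatter is artificial.)

1. Amounts first: the flask holds solid substrate, starting material (A, what is dissolved) and target, each counted as a fraction of the solid substrate charged.

the same everywhere: solid substrate 0.98 M
- beta: free catalyst 0.1 mol%; run made earlier
- flask: free catalyst 0.2 mol%; time 30 min

beta run (percent of the solid substrate charged)

| time / min | target / % | starting material / % | solid substrate / % |
|---|---|---|---|
| 0.500 | 0.1 | 34.9 | 63.7 |
| 1.00 | 1.4 | 52.3 | 46.1 |
| 2.50 | 5.6 | 67.1 | 26.8 |
| 6.00 | 13.2 | 70.5 | 16.5 |

(scatter of a reading: 0.5 percentage points)

- solid substrate is a solid; its amount is given per volume of the solution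
- the analysis behind the earlier runs scatters by 0.5 percentage points, standard deviation
- at the start none of the solid substrate is in solution
- starting material means what is dissolved; the solid is not counted in it
- no earlier run changes the charge of free catalyst; that part of a forecast is a guess
- starting material is what solid substrate becomes in solution

- the target standing at 30 min, as a percentage of the solid substrate charged
- concentration of starting material in solution at 15 min, in percent of saturation
- the change that raises the amount of target at 30 min, in percent of the solid substrate charged most ("none" if none brings more than 2 percentage points) (cedar / alder / elm / none)
- amount of target at 30 min, in percent of the solid substrate charged, after elm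

- cedar: doubling the amount of free catalyst, all else as stated
- alder: doubling the solubility of the solid substrate, all else as stated
- elm: doubling the dissolution coefficient of the solid substrate, all else as stated

2. In the beta run, target rose by 0.0260 min⁻¹ between the first two readings and by 0.0217 min⁻¹ between the last two, while A went from 34.9% to twice that. Within the scatter of 0.5 percentage points, this looks zero order in A. So we replace the curve by its chord: r, the mean velocity of target over the beta run between first and last reading 0.0238 min⁻¹.

3. Guessing proportion to catalyst, the flask runs at v = 0.0476 min⁻¹, starting from 0.500 min.

4. With A held near 70.5%, the last reading of the beta run, we reckon that the solid in the flask lasts until target reaches 29.5%, which v puts at 6.70 min, earlier than 15 min. After that, A is what target has not taken.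

5. The chord holds only down to A = 34.9%, the lowest A it covers, reached at 14.2 min. Below it we take first-order decay with k = v/A = 0.136 min⁻¹. We reckon A = 4.02% at 30 min, so 96.0% target. At 15 min, taking 70.5% as saturation, we reckon 44.4%. Cedar can still take up the 4.02% left, and elm should leave y about where it stands.

6. The forecast gave 82% (62% to 90%), 57% (42% to 92%), cedar and 82.7% (63% to 91%), on the ground “I guess rate is proportional to catalyst, k ≈ 0.075/min”. It is first order throughout, where we are not.

7. The flask gives 94.9% and 48.7%; the best change is cedar, worth 4.9 points, and elm gives 95.1%.

    2 starting material → self-condensation product (k = 3.74 × 10⁻⁶ M⁻¹ s⁻¹)
    solid substrate ⇌ starting material, rate k2*(cs2 - [starting material]) while solid is left; crystals form when [starting material] > cs2 (solubility = 0.700 M, k = 0.0231 s⁻¹)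
    starting material + free catalyst → catalyst intermediate (k = 1.49 M⁻¹ s⁻¹)
    catalyst intermediate → free catalyst + target (k = 0.670 s⁻¹)

8. Between 3.00 min and 15.0 min, target in the flask rose at 0.0439 min⁻¹, against v of 0.0476 min⁻¹. Carried to the same flask read at 8.0 min, v gives 35.7% target, and that reading holds 36.2%.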